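I began from a leftover. A single-handed reagent turns a racemic pair of substrates into left-handed and right-handed product. Pooled at 10.0 h, the oak, maple and birch runs left 33.3% of the left-handed substrate's charge and 62.0% of the right-handed substrate's. Each substrate was half of the charge, so I doubled the product readings before subtracting them. My decision was whether to stop at 12 h (red) or run on to 50 h (blue).

| flask | left-handed substrate | right-handed substrate | gas | racemization catalyst | impurity | remark | time |
|---|---|---|---|---|---|---|---|
| oak | 0.050 M | 0.050 M | 11 mM (held) | 0.5 mol% | 0.085 mM | run made earlier |  |
| maple | 0.050 M | 0.050 M | 11 mM (held) | 0.5 mol% | 0.13 mM | run made earlier |  |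
| birch | 0.050 M | 0.050 M | 11 mM (held) | 0.75 mol% | 0.17 mM | run made earlier |  |
| red | 0.050 M | 0.050 M | 11 mM (held) | 0.5 mol% | 0.17 mM |  | 12 h |
| blue | 0.050 M | 0.050 M | 11 mM (held) | 0.5 mol% | 0.17 mM |  | 50 h |

| run | time / h | left-handed product / % | right-handed product / % |
|---|---|---|---|
| oak | 1.33 | 10 | 0 |
| oak | 3.00 | 12 | 5 |
| oak | 4.00 | 18 | 6 |
| oak | 6.00 | 22 | 13 |
| oak | 8.00 | 29 | 16 |
| oak | 10.0 | 33 | 17 |
| maple | 1.33 | 4 | 0 |
| maple | 3.00 | 14 | 8 |
| maple | 4.00 | 16 | 10 |
| maple | 6.00 | 21 | 8 |
| maple | 8.00 | 29 | 18 |
| maple | 10.0 | 35 | 21 |
| birch | 0.833 | 2 | 3 |
| birch | 1.33 | 7 | 2 |
| birch | 2.50 | 8 | 1 |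
| birch | 5.00 | 19 | 11 |
| birch | 10.0 | 32 | 19 |

(standard deviation of a reading: 2 percentage points)

* the winner by excess of left-handed product over right-handed product in the product; "neither" if no more than 2 percentage points parts them (red / blue / neither)
* excess of left-handed product over right-handed product in the product at the end, red
* excess of left-handed product over right-handed product in the product at the end, blue

- reagent is single-handed; left-handed substrate and right-handed substrate are mirror images of each other, charged as a racemate, each of them at the stated concentration
- what was read earlier has a scatter of 2 percentage points, one standard deviation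
- at the start none of the gas is in solution
- an excess is the difference of the two amounts in percent of their sum
- an excess is below zero if the other one leads
- the handed part of reagent does not stay in what it makes, so the products of the two hands are mirror images too

The reagent meets both substrates at one concentration. Suppose each substrate falls pseudo-first-order at that concentration and no racemization feeds one from the other. Then the reagent cancels from the ratio of the logarithms:

ln(33.3%) / ln(62.0%) = 2.30

I called this the leftover ratio, the logarithm of the left-handed leftover over that of the right-handed leftover, which under that supposition is the selectivity factor. It was a reading, with a scatter of 2 percentage points in each point.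

Next I assumed the reagent concentration stayed as it was. A later leftover is then the leftover at 10.0 h raised to the time over 10.0 h. The excess is the gap between the leftovers over what the two lost together:

red, 12 h: leftovers 26.8% and 56.3%, excess 25.3%

blue, 50 h: leftovers 0.412% and 9.16%, excess 4.59%

So I chose to stop at red, which by this reckoning held 21 points more excess than blue.

The forecast also chose red, but with higher figures of 27% and 8%, holding that “racemization is not keeping the substrate balanced”.

Red gave 21.3% and blue 6.76%, against my 25.3% and 4.59%, so red won.

    left-handed substrate + racemization catalyst ⇌ right-handed substrate + racemization catalyst, rate k1*[racemization catalyst]*[left-handed substrate] forward; the back reaction follows from the equilibrium constant (k = 420 /M/h)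
    2 racemization catalyst ⇌ resting dimer (K = 59000 /M, k = 1900 /M/h)
    racemization catalyst + impurity → spent catalyst (k = 1.70 × 10⁵ /M/h)
    reagent + right-handed substrate → right-handed product (k = 7.60 /M/h)
    gas ⇌ reagent, rate k5*(csat - [reagent]) (kL = 1.60 /h)
    reagent + left-handed substrate → left-handed product (k = 15.0 /M/h)

At the end of blue, 68.0% of the catalyst charged stood as spent catalyst, 23.1% as resting dimer and 8.86% as free racemization catalyst. Blue's leftovers of 0.26% and 1.9% give a leftover ratio of 1.50. The neighbour flask is blue with 6.8 × 10⁻⁴ M of impurity, and it ended with 99.9% as spent catalyst. Its leftovers of 0.073% and 2.6% give a leftover ratio of 1.98, and its excess was 1.27%.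

The data come from a simulation for substances that don't exist; noise was put on by code.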